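## Retrosynthetic overview

1. Feature: the core is a 6-oxabicyclo[3.2.1]octane-7,8-dione (C1 prenyl bridgehead, C2H2, C3H-prenyl, C4Me2, C5 acyl bridgehead, O6, C7 lactone C=O, C8 ketone). C1 lies between C7=O and C8=O, and the C4–C3–C2 bridge is a disguised 1,1-dimethylallyl group on C5.
2. Target 18 ⇒ C3-allyl bicycle 16 (cross-metathesis) ⇒ cut C1–C2 and C3–CH2 to give 3-bromofuran-2,4-dione 13 and allyltributylstannane 14 (radical 6-endo closure, then allylation).
3. 13 ⇒ tetronic acid 12 (bromination) ⇒ ester 11 (Dieckmann, C1–C8 bond) ⇒ tertiary alcohol 8 and 5-methylhex-4-enoic acid 9.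
4. 8 ⇒ prenyl ether 7 ([2,3]-Wittig, forms C4–C5 and sets C5) ⇒ diazo keto ester 5 and prenol 6 ⇒ (R)-2-methylbutanoic acid 1 and malonate 2.
5. Ring order: the γ-lactone ring (C1–C7–O6–C5–C8) closes in step 6, and the cyclohexanone ring (C1–C2–C3–C4–C5–C8) closes in step 8.

Key step: step 8

Assumption: the facial sense of the Ni(II)/N,N'-dioxide catalyst on ether 7 cannot be predicted safely, so both ligand antipodes are tested and the one giving (2S)-8 is used. Compound 8 and its C2 epimer are diastereomers, so the assignment can be checked and the material upgraded by chromatography.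

## Route

Step 1
Reactants: 1 (R)-2-methylbutanoic acid; 2 potassium methyl malonate
Product: 4 methyl (4R)-4-methyl-3-oxohexanoate, via acyl imidazolide 3 (not isolated)
Conditions: CDI, THF, rt; then 2, MgCl2, Et3N (pre-stirred in MeCN), rt to 40 °C; 1 M HCl work-up
Reagents that add atoms: potassium methyl malonate (2), COC(=O)CC(=O)[O-].[K+]; 1,1'-carbonyldiimidazole, O=C(n1ccnc1)n1ccnc1 (imidazolyl group, retained only in 3)
Why: Masamune–Brooks C-acylation of the magnesium malonate half-ester enolate by the acyl imidazolide, followed by decarboxylation, holds the product as its C2 chelated enolate, so the C4 stereocentre taken from 1 should pass through unchanged.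

Step 2
Reactants: 4 methyl (4R)-4-methyl-3-oxohexanoate
Product: 5 methyl (4R)-2-diazo-4-methyl-3-oxohexanoate
Conditions: 4-acetamidobenzenesulfonyl azide, Et3N, MeCN, 0 °C to rt
Reagents that add atoms: 4-acetamidobenzenesulfonyl azide, CC(=O)Nc1ccc(cc1)S(=O)(=O)N=[N+]=[N-]
Why: Regitz diazo transfer needs only an amine base, which deprotonates the active C2 methylene alone, so C4 is not touched and no stereocentre is formed.

Step 3
Reactants: 5 methyl (4R)-2-diazo-4-methyl-3-oxohexanoate; 6 prenol
Product: 7 methyl (4R)-4-methyl-2-[(3-methylbut-2-en-1-yl)oxy]-3-oxohexanoate (both C2 epimers)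
Conditions: Rh2(OAc)4 (1 mol %), 6 (3 equiv), CH2Cl2, rt, slow addition of 5
Reagents that add atoms: prenol (6), CC(C)=CCO
Why: Rh(II)-carbenoid O–H insertion of an acceptor/acceptor diazo compound into a primary alcohol outruns cyclopropanation; at rt the first-formed enol, with its hindered prenyl terminus, should tautomerise to the ether rather than undergo a [3,3] shift, and the unselective C2 centre is erased in step 4.

Step 4
Reactants: 7 methyl (4R)-4-methyl-2-[(3-methylbut-2-en-1-yl)oxy]-3-oxohexanoate
Product: 8 methyl (2S,4R)-2-hydroxy-4-methyl-2-(2-methylbut-3-en-2-yl)-3-oxohexanoate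
Conditions: Ni(OTf)2 with a C2-symmetric chiral N,N'-dioxide (from pipecolic acid and 2,6-diisopropylaniline, 1,3-propylene linker; 10 mol %), Et3N (20 mol %), CH2Cl2, 30 °C; chromatography
Reagents that add atoms: none
Why: In this catalytic asymmetric [2,3]-Wittig rearrangement of a 2-allyloxy-1,3-dicarbonyl compound, both C2 epimers converge on one Ni-chelated enolate whose open face bonds to the CMe2 terminus through a five-membered envelope transition state, so the ligand sets C2 as S (catalyst control, with little bias from the remote Me/Et centre) while the 1,1-dimethylallyl group and the tertiary carbinol appear.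

Step 5
Reactants: 8 methyl (2S,4R)-2-hydroxy-4-methyl-2-(2-methylbut-3-en-2-yl)-3-oxohexanoate; 9 5-methylhex-4-enoic acid
Product: 11 methyl (2S,4R)-4-methyl-2-(2-methylbut-3-en-2-yl)-2-[(5-methylhex-4-enoyl)oxy]-3-oxohexanoate, via 5-methylhex-4-enoyl chloride 10 (not isolated)
Conditions: 9, Me2C=C(Cl)NMe2, CH2Cl2, 0 °C to rt; separately 8, LiHMDS (1.05 equiv), THF, −78 °C; then 10 (1.5 equiv), −78 to 0 °C
Reagents that add atoms: 5-methylhex-4-enoic acid (9), CC(C)=CCCC(=O)O; 1-chloro-N,N,2-trimethylprop-1-en-1-amine, CC(C)=C(Cl)N(C)C (chlorine, retained only in 10)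
Why: O-acylation of a preformed lithium alkoxide with an acid chloride is the standard method for hindered tertiary alcohols; the chloroenamine makes 10 without HCl and so spares the trisubstituted alkene, and one equivalent of base removes only the O–H proton, leaving both stereocentres untouched.

Step 6
Reactants: 11 methyl (2S,4R)-4-methyl-2-(2-methylbut-3-en-2-yl)-2-[(5-methylhex-4-enoyl)oxy]-3-oxohexanoate
Product: 12 (5R)-4-hydroxy-3-(3-methylbut-2-en-1-yl)-5-[(2R)-2-methylbutanoyl]-5-(2-methylbut-3-en-2-yl)furan-2(5H)-one
Conditions: LiHMDS (2.2 equiv), THF, −78 to −20 °C; cold 1 M HCl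
Reagents that add atoms: none
Why: In this Dieckmann condensation, addition of the hexenoate enolate to the crowded ketone is reversible, whereas attack on the methyl ester ends in the stable tetronate anion; C5 carries no hydrogen, and enolisation at the sec-butyl CH would give a tetrasubstituted enolate with severe A(1,3) strain against C5, so both centres should hold (the 5R descriptor reflects only a CIP priority change).

Step 7
Reactants: 12 (5R)-4-hydroxy-3-(3-methylbut-2-en-1-yl)-5-[(2R)-2-methylbutanoyl]-5-(2-methylbut-3-en-2-yl)furan-2(5H)-one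
Product: 13 (5S)-3-bromo-3-(3-methylbut-2-en-1-yl)-5-[(2R)-2-methylbutanoyl]-5-(2-methylbut-3-en-2-yl)furan-2,4(3H,5H)-dione (C3 epimers, used together)
Conditions: NBS (1.05 equiv), CH2Cl2, −78 to −30 °C, dark; cold filtration through silica, used at once
Reagents that add atoms: N-bromosuccinimide, O=C1CCC(=O)N1Br
Why: Electrophilic α-bromination of the enolic 1,3-dicarbonyl unit at C3 is much faster at low temperature than attack on the isolated alkenes, and the new C–Br centre needs no control because step 8 planarises it.

Step 8
Reactants: 13 (5S)-3-bromo-3-(3-methylbut-2-en-1-yl)-5-[(2R)-2-methylbutanoyl]-5-(2-methylbut-3-en-2-yl)furan-2,4(3H,5H)-dione; 14 allyltributylstannane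
Product: 16 (1S,3S,5S)-4,4-dimethyl-1-(3-methylbut-2-en-1-yl)-5-[(2R)-2-methylbutanoyl]-3-(prop-2-en-1-yl)-6-oxabicyclo[3.2.1]octane-7,8-dione, via bicyclic C3 bromide 15 (not isolated)
Conditions: Et3B (0.2 equiv), air, PhH (0.05 M), rt, until 13 is consumed; then 14 (10 equiv), Et3B (0.5 equiv in portions), air, rt to 40 °C, same flask; KF work-up
Reagents that add atoms: allyltributylstannane (14), C=CC[Sn](CCCC)(CCCC)CCCC
Why: Ethyl radicals from Et3B/O2 abstract bromine from either epimer of 13 to give one planar, electrophilic C1 radical delocalised into C7=O and C8=O, which adds to the unsubstituted vinyl terminus (C1–C2), and the secondary C3 radical then takes bromine from a second molecule of 13 and carries the chain to 15; this is a bromine-atom-transfer radical cyclisation of an α-bromo-β-dicarbonyl compound, in which premature return of bromine to C1 is merely degenerate. The cyclohexanone ring C1–C2–C3–C4–C5–C8 closes 6-endo-trig, the usual course for 5-hexenyl radicals with the carbonyl group inside the forming ring, and 5-exo closure is further disfavoured because it would attack the CH next to CMe2 and build a strained 2-oxabicyclo[2.2.1]heptane-3,7-dione. C1 is controlled by C5, since the three-carbon bridge can span the furanone only on the face that carries the dimethylallyl group, so the bridgehead becomes 1S. Once 13 is gone the stannane is added, and Bu3Sn• regenerates the C3 radical from 15, which adds to the stannane and expels Bu3Sn• (Keck allylation, SH2'). C3 is controlled by the bicycle, because on the chair cyclohexanone the O6–C7 bridge is axial at C1 and C5 and lies directly under C3, so the stannane approaches the opposite face and the allyl group ends equatorial (3S). The step needs ring closure before allyl capture (met by withholding the stannane), 6-endo regiochemistry (met by strain and the C4 gem-dimethyl group) and no attack of the C3 radical on the C1 prenyl group (met because that group is equatorial at the bridgehead and points away from C3).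

Step 9
Reactants: 16 (1S,3S,5S)-4,4-dimethyl-1-(3-methylbut-2-en-1-yl)-5-[(2R)-2-methylbutanoyl]-3-(prop-2-en-1-yl)-6-oxabicyclo[3.2.1]octane-7,8-dione; 17 2-methyl-2-butene
Product: 18 (1S,3S,5S)-4,4-dimethyl-1,3-bis(3-methylbut-2-en-1-yl)-5-[(2R)-2-methylbutanoyl]-6-oxabicyclo[3.2.1]octane-7,8-dione (target)
Conditions: Hoveyda–Grubbs second-generation catalyst (5 mol %), 17/CH2Cl2 (1:1), 40 °C, sealed tube
Reagents that add atoms: 2-methyl-2-butene (17), CC=C(C)C
Why: Olefin cross-metathesis of the only terminal alkene with excess 2-methyl-2-butene caps it as the trisubstituted prenyl group; the C1 prenyl group can react only degenerately, the 1,3-diequatorial side chains are too far apart for ring closure, and no stereocentre is touched.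

## Compound list

1 | (R)-2-methylbutanoic acid | CC[C@@H](C)C(=O)O | starting material
2 | potassium methyl malonate | COC(=O)CC(=O)[O-].[K+] | starting material
3 | (2R)-1-(imidazol-1-yl)-2-methylbutan-1-one | CC[C@@H](C)C(=O)n1ccnc1 | intermediate (not isolated)
4 | methyl (4R)-4-methyl-3-oxohexanoate | CC[C@@H](C)C(=O)CC(=O)OC | intermediate
5 | methyl (4R)-2-diazo-4-methyl-3-oxohexanoate | CC[C@@H](C)C(=O)C(=[N+]=[N-])C(=O)OC | intermediate
6 | prenol (3-methylbut-2-en-1-ol) | CC(C)=CCO | starting material
7 | methyl (4R)-4-methyl-2-[(3-methylbut-2-en-1-yl)oxy]-3-oxohexanoate, both C2 epimers | CC[C@@H](C)C(=O)C(OCC=C(C)C)C(=O)OC | intermediate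
8 | methyl (2S,4R)-2-hydroxy-4-methyl-2-(2-methylbut-3-en-2-yl)-3-oxohexanoate | CC[C@@H](C)C(=O)[C@](O)(C(=O)OC)C(C)(C)C=C | intermediate
9 | 5-methylhex-4-enoic acid | CC(C)=CCCC(=O)O | starting material
10 | 5-methylhex-4-enoyl chloride | CC(C)=CCCC(=O)Cl | intermediate (not isolated)
11 | methyl (2S,4R)-4-methyl-2-(2-methylbut-3-en-2-yl)-2-[(5-methylhex-4-enoyl)oxy]-3-oxohexanoate | CC[C@@H](C)C(=O)[C@](OC(=O)CCC=C(C)C)(C(=O)OC)C(C)(C)C=C | intermediate
12 | (5R)-4-hydroxy-3-(3-methylbut-2-en-1-yl)-5-[(2R)-2-methylbutanoyl]-5-(2-methylbut-3-en-2-yl)furan-2(5H)-one | CC[C@@H](C)C(=O)[C@@]1(OC(=O)C(CC=C(C)C)=C1O)C(C)(C)C=C | intermediate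
13 | (5S)-3-bromo-3-(3-methylbut-2-en-1-yl)-5-[(2R)-2-methylbutanoyl]-5-(2-methylbut-3-en-2-yl)furan-2,4(3H,5H)-dione, C3 epimers used together, (3S) epimer drawn | CC[C@@H](C)C(=O)[C@@]1(OC(=O)[C@](Br)(CC=C(C)C)C1=O)C(C)(C)C=C | intermediate
14 | allyltributylstannane | C=CC[Sn](CCCC)(CCCC)CCCC | starting material
15 | (1S,3S,5S)-3-bromo-4,4-dimethyl-1-(3-methylbut-2-en-1-yl)-5-[(2R)-2-methylbutanoyl]-6-oxabicyclo[3.2.1]octane-7,8-dione, exo bromide drawn, C3 configuration of no consequence | CC[C@@H](C)C(=O)[C@@]12OC(=O)[C@@](CC=C(C)C)(C[C@H](Br)C1(C)C)C2=O | intermediate (not isolated)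
16 | (1S,3S,5S)-4,4-dimethyl-1-(3-methylbut-2-en-1-yl)-5-[(2R)-2-methylbutanoyl]-3-(prop-2-en-1-yl)-6-oxabicyclo[3.2.1]octane-7,8-dione | CC[C@@H](C)C(=O)[C@@]12OC(=O)[C@@](CC=C(C)C)(C[C@H](CC=C)C1(C)C)C2=O | intermediate
17 | 2-methyl-2-butene | CC=C(C)C | starting material
18 | (1S,3S,5S)-4,4-dimethyl-1,3-bis(3-methylbut-2-en-1-yl)-5-[(2R)-2-methylbutanoyl]-6-oxabicyclo[3.2.1]octane-7,8-dione | CC[C@@H](C)C(=O)[C@@]12OC(=O)[C@@](CC=C(C)C)(C[C@H](CC=C(C)C)C1(C)C)C2=O | target

## Step count and risks

Total step count: 9. Longest linear sequence: 9 steps (1 to 18).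

**Step 8 (most at risk).**
- The positive bromine of 13 may pass ionically to the electron-rich prenyl double bond before a chain is established.
- The C1 radical may be consumed by Et3B through boron enolate formation, which amounts to net reduction.
- Allyl capture may occur at C1 if the stannane meets unreacted 13.
- The regenerated C3 radical may fragment, by reversal of the ring closure or by cleavage of the crowded C4–C5 bond, in competition with its slow addition to the stannane. The ring bonds overlap poorly with the axial-type orbital of the chair.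
- Facial selectivity at C3 may erode because the axial C4 methyl group also crowds the open face.

The fallback sets out from 12 and returns at 16. It removes the positive halogen and separates the two bond formations. Compound 12 is selenenylated at C3 with PhSeCl/pyridine (CH2Cl2, −78 °C) to the 3-phenylselanyl dione F1. Irradiation in benzene then brings about phenylselanyl group-transfer cyclisation to the bicyclic C3 selenide F2, which is isolated, purified and assigned. A separate Keck allylation of F2 with concentrated 14 (Et3B/air or AIBN) gives 16.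

**Step 4.**
- Bond formation between two fully substituted carbons may be slow.
- Material may leak into the [3,3] shift of the enol form or into an α-ketol shift of the product.
- The product may inhibit the catalyst by chelation.
- Facial selectivity on the enolate may be poor.

The fallback sets out from 5 and returns at 8. It replaces the rearrangement by a carbonyl addition. Compound 5 is oxidised with dimethyldioxirane in acetone to the vicinal tricarbonyl compound methyl (4R)-4-methyl-2,3-dioxohexanoate F3, which is handled as its hydrate and dried over molecular sieves. Prenylboronic acid pinacol ester then adds to the most electrophilic, central C2 carbonyl through a closed six-membered transition state with allylic transposition. An optional 3,3'-disubstituted BINOL catalyst may bias the face. The addition gives 8 together with its (2R,4R) epimer F4, and the two diastereomers are separated by chromatography.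

**Step 6.**
- The ester enolate may add to the neighbouring ketone rather than to the ester.
- Liberated methoxide may cleave the 2-methylbutanoyl group by a retro-Claisen reaction.
- Proton exchange at the sec-butyl methine under excess strong base may erode the (R) centre.

The fallback sets out from 8 and returns at 12. It uses a doubly activated methylene so that a mild base suffices, and it delivers the prenyl group afterwards.
- Compound 8 is heated with Meldrum's acid (toluene, 100 °C). The carboxyketene formed acylates the hindered hydroxyl group under neutral conditions to give the hydrogen malonate of 8 F5.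
- Coupling of F5 with prenol 6 (EDC, DMAP) gives the mixed prenyl malonate F6.
- Lacey–Dieckmann closure with KOtBu (1.1 equiv, THF, 0 °C) gives the prenyl tetronic acid-3-carboxylate F7.
- Pd(PPh3)4 (5 mol %, THF, rt) effects Tsuji decarboxylative allylation. The soft tetronate attacks the unsubstituted terminus of the π-prenyl complex at C3 to give 12.

## Further compounds

F1 | step 8 | (5S)-3-(3-methylbut-2-en-1-yl)-5-[(2R)-2-methylbutanoyl]-5-(2-methylbut-3-en-2-yl)-3-(phenylselanyl)furan-2,4(3H,5H)-dione, C3 epimers | CC[C@@H](C)C(=O)[C@@]1(OC(=O)C([Se]c2ccccc2)(CC=C(C)C)C1=O)C(C)(C)C=C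
F2 | step 8 | (1S,3S,5S)-4,4-dimethyl-1-(3-methylbut-2-en-1-yl)-5-[(2R)-2-methylbutanoyl]-3-(phenylselanyl)-6-oxabicyclo[3.2.1]octane-7,8-dione | CC[C@@H](C)C(=O)[C@@]12OC(=O)[C@@](CC=C(C)C)(C[C@H]([Se]c3ccccc3)C1(C)C)C2=O
F3 | step 4 | methyl (4R)-4-methyl-2,3-dioxohexanoate | CC[C@@H](C)C(=O)C(=O)C(=O)OC
F4 | step 4 | methyl (2R,4R)-2-hydroxy-4-methyl-2-(2-methylbut-3-en-2-yl)-3-oxohexanoate | CC[C@@H](C)C(=O)[C@@](O)(C(=O)OC)C(C)(C)C=C
F5 | step 6 | hydrogen malonate of 8 (O-(carboxyacetyl) derivative) | CC[C@@H](C)C(=O)[C@](OC(=O)CC(=O)O)(C(=O)OC)C(C)(C)C=C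
F6 | step 6 | mixed malonate of 8 and prenol | CC[C@@H](C)C(=O)[C@](OC(=O)CC(=O)OCC=C(C)C)(C(=O)OC)C(C)(C)C=C
F7 | step 6 | 3-methylbut-2-en-1-yl (5R)-4-hydroxy-5-[(2R)-2-methylbutanoyl]-5-(2-methylbut-3-en-2-yl)-2-oxo-2,5-dihydrofuran-3-carboxylate | CC[C@@H](C)C(=O)[C@@]1(OC(=O)C(C(=O)OCC=C(C)C)=C1O)C(C)(C)C=C
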